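**Retrosynthetic overview**
- Target 18 comes from tribenzyl depside 17 by one hydrogenolysis of two benzyl ethers and the benzyl ester.
- Ring A of 17 (C1 ester carbonyl, C2 OMe, C4 OH, C6 propyl) is cut at C1–C2 and C5–C6. This gives diene 14, which supplies C2–C5 with both oxygens already differentiated, and the alkyne of aryl hex-2-ynoate 11, which supplies C1 and C6.
- Ring B of 11 is the purchased arene of divarinol 1. Its dibenzyl ether 2 is lithiated between the two oxygens and oxidised (ring B C3–O), then formylated at one of two symmetry-equivalent CH positions (ring B C1 carbon). The phenol is acylated with hex-2-ynoic acid 8 and CHO is taken to CO2Bn.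
- Diene 14 comes from 1,1-dimethoxyethene 12 by C-acetylation and enol silylation.
- Ring order: ring B is bought, ring A is formed last in the key step.

Key step: step 9

Assumption: the target has no stereocentre and no configurationally stable axis, so it is achiral; "single enantiomer" is read as the constitution drawn and no stereocontrol is needed.

**Step 1**
Reactants: 1 5-propylbenzene-1,3-diol (divarinol)
Product: 2 1,3-bis(benzyloxy)-5-propylbenzene
Conditions: BnBr (2.3 equiv), K2CO3, DMF, 60 °C
Reagents that add atoms: benzyl bromide, BrCc1ccccc1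
Why: Williamson ether synthesis on both phenoxides should give the symmetric diether, whose benzyl groups last until the final hydrogenolysis.

**Step 2**
Reactants: 2 1,3-bis(benzyloxy)-5-propylbenzene
Product: 5 2,6-bis(benzyloxy)-4-propylphenol, via aryllithium 3 (not isolated), via dimethyl arylboronate 4 (not isolated)
Conditions: n-BuLi, THF, 0 °C; B(OMe)3, −78 °C → rt; then AcOH, 30% H2O2, 0 °C → rt
Reagents that add atoms: hydrogen peroxide, OO
Why: Directed ortho-metalation should take place at the one CH flanked by both alkoxy groups, and borylation followed by oxidative C–B to C–O cleavage turns that carbanion into the phenol (metalation–borylation–oxidation).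

**Step 3**
Reactants: 5 2,6-bis(benzyloxy)-4-propylphenol
Product: 7 2,4-bis(benzyloxy)-3-hydroxy-6-propylbenzaldehyde, via iminium chloride 6 (not isolated)
Conditions: POCl3, DMF, 0 → 60 °C; then H2O, 50 °C
Reagents that add atoms: N,N-dimethylformamide, CN(C)C=O; water, O
Why: Vilsmeier–Haack formylation should attack one of the two symmetry-equivalent ring CH positions, each ortho to one benzyloxy group and para to the other, so only one regioisomer can form.

**Step 4**
Reactants: 7 2,4-bis(benzyloxy)-3-hydroxy-6-propylbenzaldehyde; 8 hex-2-ynoic acid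
Product: 9 2,6-bis(benzyloxy)-3-formyl-4-propylphenyl hex-2-ynoate
Conditions: DCC, DMAP (5 mol %), CH2Cl2, 0 °C → rt
Reagents that add atoms: none
Why: Steglich esterification should acylate the phenol despite its two flanking benzyloxy groups, because the rod-shaped alkynoyl donor is unhindered; the ester also masks the oxidation-prone phenol for step 5.

**Step 5**
Reactants: 9 2,6-bis(benzyloxy)-3-formyl-4-propylphenyl hex-2-ynoate
Product: 10 2,4-bis(benzyloxy)-3-(hex-2-ynoyloxy)-6-propylbenzoic acid
Conditions: NaClO2, NaH2PO4, 2-methylbut-2-ene (excess), t-BuOH/THF/H2O, 0 °C → rt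
Reagents that add atoms: sodium chlorite, [Na+].[O-]Cl=O
Why: Pinnick oxidation should convert the hindered aryl aldehyde into the acid without touching the alkyne, the aryl ester or the benzyl ethers, the alkene scavenger keeping hypochlorous acid off the electron-rich ring.

**Step 6**
Reactants: 10 2,4-bis(benzyloxy)-3-(hex-2-ynoyloxy)-6-propylbenzoic acid
Product: 11 benzyl 2,4-bis(benzyloxy)-3-(hex-2-ynoyloxy)-6-propylbenzoate
Conditions: BnBr, KHCO3, DMF, rt
Reagents that add atoms: benzyl bromide, BrCc1ccccc1
Why: SN2 O-alkylation of the carboxylate takes place at the benzylic carbon and is therefore insensitive to the two ortho substituents, and bicarbonate is too weak a base and nucleophile to cleave the aryl ynoate.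

**Step 7**
Reactants: 12 1,1-dimethoxyethene
Product: 13 4,4-dimethoxybut-3-en-2-one
Conditions: AcCl, Et3N, Et2O, 0 °C → rt
Reagents that add atoms: acetyl chloride, CC(=O)Cl
Why: C-acylation of the nucleophilic ketene acetal gives a dialkoxycarbenium ion that loses its acidic α-proton to triethylamine (acylation of a ketene acetal by addition–elimination).

**Step 8**
Reactants: 13 4,4-dimethoxybut-3-en-2-one
Product: 14 1,1-dimethoxy-3-(trimethylsilyloxy)buta-1,3-diene
Conditions: Me3SiCl, Et3N, ZnCl2 (cat.), toluene, 40 °C; distilled and used at once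
Reagents that add atoms: chlorotrimethylsilane, C[Si](C)(C)Cl
Why: Silyl enol ether formation at the methyl ketone, the only enolisable position, is the standard entry to 1-alkoxy-3-silyloxybutadienes.

**Step 9**
Reactants: 11 benzyl 2,4-bis(benzyloxy)-3-(hex-2-ynoyloxy)-6-propylbenzoate; 14 1,1-dimethoxy-3-(trimethylsilyloxy)buta-1,3-diene
Product: 17 benzyl 2,4-bis(benzyloxy)-3-[(4-hydroxy-2-methoxy-6-propylbenzoyl)oxy]-6-propylbenzoate, via cyclohexadiene cycloadduct 15 (not isolated), via aryl trimethylsilyl ether 16 (not isolated)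
Conditions: 14 (4 equiv), toluene, 120 °C, sealed tube; then 0.5 M HCl, THF, rt
Reagents that add atoms: none
Why: The electron-rich diene 14 should add across the ester-activated triple bond of 11 in a polarised, asynchronous [4+2] cycloaddition, the closest known reaction type being the Diels–Alder benzannulation of 1,1-dialkoxy-3-silyloxybutadienes with simple alk-2-ynoates to 4-hydroxy-2-alkoxy-6-alkylbenzoates. Ring A is closed as a six-membered carbocycle by intermolecular cycloaddition, the diene CH2 bonding to the propyl-bearing β-carbon (C5–C6) and the acetal carbon to the α-carbon (C1–C2). Cycloadduct 15 then loses methanol by 1,4-elimination to aryl silyl ether 16, which is hydrolysed in the acidic work-up; no stereocentre is formed. The step needs regioselectivity, and the substrate secures it: the CH2 terminus carries the largest HOMO coefficient (pushed by the 3-silyloxy and the 1,1-dimethoxy groups) and the β-carbon of the ynoate the largest LUMO coefficient, so the acetal oxygen must end up as the C2 methyl ether and the silyloxy oxygen as the free C4 hydroxyl. Chemoselectivity should follow because the ynoate is the only electron-poor π-bond and an aryl ester activates it more than an alkyl ester would. The benzyl ethers and the benzyl ester are inert to heat and dilute acid.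

**Step 10**
Reactants: 17 benzyl 2,4-bis(benzyloxy)-3-[(4-hydroxy-2-methoxy-6-propylbenzoyl)oxy]-6-propylbenzoate
Product: 18 2,4-dihydroxy-3-[(4-hydroxy-2-methoxy-6-propylbenzoyl)oxy]-6-propylbenzoic acid (target)
Conditions: H2 (1 atm), 10% Pd/C, EtOAc, rt
Reagents that add atoms: none
Why: Catalytic hydrogenolysis should cleave the two benzyl ethers and the benzyl ester in one operation under neutral conditions that leave the depside ester, the methyl ether and the decarboxylation-prone salicylic acid intact.

**Compound list**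
1 | 5-propylbenzene-1,3-diol (divarinol) | CCCc1cc(O)cc(O)c1 | starting material
2 | 1,3-bis(benzyloxy)-5-propylbenzene | CCCc1cc(OCc2ccccc2)cc(OCc2ccccc2)c1 | intermediate
3 | [2,6-bis(benzyloxy)-4-propylphenyl]lithium | CCCc1cc(OCc2ccccc2)c([Li])c(OCc2ccccc2)c1 | intermediate
4 | dimethyl [2,6-bis(benzyloxy)-4-propylphenyl]boronate | CCCc1cc(OCc2ccccc2)c(B(OC)OC)c(OCc2ccccc2)c1 | intermediate
5 | 2,6-bis(benzyloxy)-4-propylphenol | CCCc1cc(OCc2ccccc2)c(O)c(OCc2ccccc2)c1 | intermediate
6 | N-{[2,4-bis(benzyloxy)-3-hydroxy-6-propylphenyl]methylidene}-N-methylmethanaminium chloride | C[N+](C)=Cc1c(CCC)cc(OCc2ccccc2)c(O)c1OCc1ccccc1.[Cl-] | intermediate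
7 | 2,4-bis(benzyloxy)-3-hydroxy-6-propylbenzaldehyde | O=Cc1c(CCC)cc(OCc2ccccc2)c(O)c1OCc1ccccc1 | intermediate
8 | hex-2-ynoic acid | CCCC#CC(=O)O | starting material
9 | 2,6-bis(benzyloxy)-3-formyl-4-propylphenyl hex-2-ynoate | CCCC#CC(=O)Oc1c(OCc2ccccc2)cc(CCC)c(C=O)c1OCc1ccccc1 | intermediate
10 | 2,4-bis(benzyloxy)-3-(hex-2-ynoyloxy)-6-propylbenzoic acid | CCCC#CC(=O)Oc1c(OCc2ccccc2)cc(CCC)c(C(=O)O)c1OCc1ccccc1 | intermediate
11 | benzyl 2,4-bis(benzyloxy)-3-(hex-2-ynoyloxy)-6-propylbenzoate | CCCC#CC(=O)Oc1c(OCc2ccccc2)cc(CCC)c(C(=O)OCc2ccccc2)c1OCc1ccccc1 | intermediate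
12 | 1,1-dimethoxyethene | C=C(OC)OC | starting material
13 | 4,4-dimethoxybut-3-en-2-one | CC(=O)C=C(OC)OC | intermediate
14 | 1,1-dimethoxy-3-(trimethylsilyloxy)buta-1,3-diene | C=C(O[Si](C)(C)C)C=C(OC)OC | intermediate
15 | benzyl 2,4-bis(benzyloxy)-3-{[6,6-dimethoxy-2-propyl-4-(trimethylsilyloxy)cyclohexa-1,4-diene-1-carbonyl]oxy}-6-propylbenzoate | CCCC1=C(C(=O)Oc2c(OCc3ccccc3)cc(CCC)c(C(=O)OCc3ccccc3)c2OCc2ccccc2)C(OC)(OC)C=C(O[Si](C)(C)C)C1 | intermediate
16 | benzyl 2,4-bis(benzyloxy)-3-{[2-methoxy-6-propyl-4-(trimethylsilyloxy)benzoyl]oxy}-6-propylbenzoate | CCCc1cc(O[Si](C)(C)C)cc(OC)c1C(=O)Oc1c(OCc2ccccc2)cc(CCC)c(C(=O)OCc2ccccc2)c1OCc1ccccc1 | intermediate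
17 | benzyl 2,4-bis(benzyloxy)-3-[(4-hydroxy-2-methoxy-6-propylbenzoyl)oxy]-6-propylbenzoate | CCCc1cc(O)cc(OC)c1C(=O)Oc1c(OCc2ccccc2)cc(CCC)c(C(=O)OCc2ccccc2)c1OCc1ccccc1 | intermediate
18 | 2,4-dihydroxy-3-[(4-hydroxy-2-methoxy-6-propylbenzoyl)oxy]-6-propylbenzoic acid | CCCc1cc(O)cc(OC)c1C(=O)Oc1c(O)cc(CCC)c(C(=O)O)c1O | target

**Step count**
Total: 10 steps. Longest linear sequence: 8 steps (steps 1–6, 9, 10); steps 7–8 are the convergent diene branch.

**Steps most likely to fail**

1. Step 9. The cycloaddition at an internal, β-propyl-substituted alkyne may be slower than thermal desilylation or oligomerisation of the diene, and methanol released at 120 °C may begin to transesterify the aryl ester.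
 Fallback (sets out from 1 and 7, comes back at 18): ring A is made beforehand and joined by classical depside esterification.
 - Vilsmeier–Haack formylation of 1 (POCl3, DMF; then H2O) should give, through N-[(2,4-dihydroxy-6-propylphenyl)methylidene]-N-methylmethanaminium chloride F1, 2,4-dihydroxy-6-propylbenzaldehyde F2.
 - The non-chelated 4-OH is benzylated (BnBr, KHCO3, MeCN) to 4-(benzyloxy)-2-hydroxy-6-propylbenzaldehyde F3.
 - The chelated 2-OH is methylated (MeI, K2CO3, DMF) to 4-(benzyloxy)-2-methoxy-6-propylbenzaldehyde F4.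
 - Pinnick oxidation gives 4-(benzyloxy)-2-methoxy-6-propylbenzoic acid F5.
 - Trifluoroacetic anhydride in toluene converts F5 into 4-(benzyloxy)-2-methoxy-6-propylbenzoic trifluoroacetic anhydride F6, which acylates phenol 7 to 2,6-bis(benzyloxy)-3-formyl-4-propylphenyl 4-(benzyloxy)-2-methoxy-6-propylbenzoate F7.
 - Pinnick oxidation gives 2,4-bis(benzyloxy)-3-{[4-(benzyloxy)-2-methoxy-6-propylbenzoyl]oxy}-6-propylbenzoic acid F8, and hydrogenolysis of its three benzyl ethers (H2, Pd/C, EtOAc) gives 18.

2. Step 2. Deprotonation at the benzylic OCH2 positions, followed by [1,2]-Wittig rearrangement, may compete with ring lithiation between the two oxygens.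
 Fallback (sets out from 1, comes back at 3): the ring carbanion is generated by halogen–metal exchange instead of deprotonation.
 - Iodination of 1 between the hydroxyls (I2, NaHCO3, H2O/THF, 0 °C) should give 2-iodo-5-propylbenzene-1,3-diol F9.
 - Benzylation (BnBr, K2CO3, DMF) gives 1,3-bis(benzyloxy)-2-iodo-5-propylbenzene F10.
 - n-BuLi in THF at −78 °C converts F10 into aryllithium 3 by iodine–lithium exchange, at a temperature where the benzylic protons are not attacked; 3 is then borylated and oxidised as in step 2.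

3. Step 3. The free phenol may be O-formylated or O-phosphorylated, attack at the carbon flanked by benzyloxy and propyl may be slow, and hydrogen chloride formed on warming may start to cleave a benzyl ether.
 Fallback (sets out from 5, comes back at 7): the formyl carbon is introduced through an aryl anion instead of electrophilic substitution.
 - Bromination of 5 (NBS, MeCN, 0 °C) should give 2,6-bis(benzyloxy)-3-bromo-4-propylphenol F11.
 - n-BuLi (2.2 equiv, THF, −78 °C) deprotonates the phenol and exchanges the bromine, giving lithium 2,6-bis(benzyloxy)-3-lithio-4-propylphenolate F12.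
 - DMF converts F12 into dilithium 2,6-bis(benzyloxy)-3-[(dimethylamino)oxidomethyl]-4-propylphenolate F13, which collapses to 7 on aqueous NH4Cl work-up.

**Further compounds**
F1 | step 9 | N-[(2,4-dihydroxy-6-propylphenyl)methylidene]-N-methylmethanaminium chloride | C[N+](C)=Cc1c(O)cc(O)cc1CCC.[Cl-]
F2 | step 9 | 2,4-dihydroxy-6-propylbenzaldehyde | CCCc1cc(O)cc(O)c1C=O
F3 | step 9 | 4-(benzyloxy)-2-hydroxy-6-propylbenzaldehyde | CCCc1cc(OCc2ccccc2)cc(O)c1C=O
F4 | step 9 | 4-(benzyloxy)-2-methoxy-6-propylbenzaldehyde | CCCc1cc(OCc2ccccc2)cc(OC)c1C=O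
F5 | step 9 | 4-(benzyloxy)-2-methoxy-6-propylbenzoic acid | CCCc1cc(OCc2ccccc2)cc(OC)c1C(=O)O
F6 | step 9 | 4-(benzyloxy)-2-methoxy-6-propylbenzoic trifluoroacetic anhydride | CCCc1cc(OCc2ccccc2)cc(OC)c1C(=O)OC(=O)C(F)(F)F
F7 | step 9 | 2,6-bis(benzyloxy)-3-formyl-4-propylphenyl 4-(benzyloxy)-2-methoxy-6-propylbenzoate | CCCc1cc(OCc2ccccc2)cc(OC)c1C(=O)Oc1c(OCc2ccccc2)cc(CCC)c(C=O)c1OCc1ccccc1
F8 | step 9 | 2,4-bis(benzyloxy)-3-{[4-(benzyloxy)-2-methoxy-6-propylbenzoyl]oxy}-6-propylbenzoic acid | CCCc1cc(OCc2ccccc2)cc(OC)c1C(=O)Oc1c(OCc2ccccc2)cc(CCC)c(C(=O)O)c1OCc1ccccc1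
F9 | step 2 | 2-iodo-5-propylbenzene-1,3-diol | CCCc1cc(O)c(I)c(O)c1
F10 | step 2 | 1,3-bis(benzyloxy)-2-iodo-5-propylbenzene | CCCc1cc(OCc2ccccc2)c(I)c(OCc2ccccc2)c1
F11 | step 3 | 2,6-bis(benzyloxy)-3-bromo-4-propylphenol | CCCc1cc(OCc2ccccc2)c(O)c(OCc2ccccc2)c1Br
F12 | step 3 | lithium 2,6-bis(benzyloxy)-3-lithio-4-propylphenolate | [Li+].[O-]c1c(OCc2ccccc2)cc(CCC)c([Li])c1OCc1ccccc1
F13 | step 3 | dilithium 2,6-bis(benzyloxy)-3-[(dimethylamino)oxidomethyl]-4-propylphenolate | [Li+].[Li+].[O-]C(N(C)C)c1c(CCC)cc(OCc2ccccc2)c([O-])c1OCc1ccccc1
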